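The plan rests on cutting the C4–C4a bond of ring C. In ring A, C4a stands para to the oxygen on C7 and beside C8a, which carries O1. Both donors therefore steer an electrophile to the very carbon that must bond to the C4 carbonyl. An intramolecular Friedel–Crafts acylation exploits this: one operation forms C4–C4a and closes the pyranone, with ring B and C2=C3 already in place. The precursor is a (Z)-2-aryl-3-aryloxyacrylic acid built from an arylacetate, a formate carbon and resorcinol monobenzyl ether. Benzyl guards O7 through the Lewis acid step, which a prenyl ether would not survive, and is swapped for prenyl last.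

Key step: step 5

Assumption: the enol derivatives before the key step are drawn as the Z isomers (oxygen substituent on the acrylate C3 cis to the carboxyl carbon), which the chosen conditions should favour. Any E isomer formed alongside is carried on unseparated, because the geometry becomes labile in the key step.

Step 1
Reactants: 1 methyl (3,4-dimethoxyphenyl)acetate
Product: 2 methyl (Z)-2-(3,4-dimethoxyphenyl)-3-hydroxyprop-2-enoate (enol form of the α-formyl ester)
Conditions: NaH (2 equiv), HCO2Me (excess), THF, 0 °C to rt; then cold 1 M HCl
Reagents that add atoms: methyl formate, COC=O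
Why: Crossed Claisen condensation (α-formylation): the ester enolate can only acylate on the non-enolisable formate, whose methoxide matches the methyl ester, and irreversible deprotonation of the acidic product pulls the equilibrium over, the freed compound resting as the hydrogen-bonded Z enol.

Step 2
Reactants: 2 methyl (Z)-2-(3,4-dimethoxyphenyl)-3-hydroxyprop-2-enoate
Product: 3 methyl (Z)-2-(3,4-dimethoxyphenyl)-3-(tosyloxy)prop-2-enoate
Conditions: TsCl, N-methylimidazole, LiOH, CH2Cl2, 0 °C to rt
Reagents that add atoms: p-toluenesulfonyl chloride (TsCl), Cc1ccc(cc1)S(=O)(=O)Cl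
Why: Stereodefined enol tosylation of an α-formyl ester: lithium holds the enolate oxygen and the ester carbonyl in a six-membered chelate, so O-sulfonylation by the N-tosylimidazolium salt made in the flask should fix the tosyloxy group cis to CO2Me (Z).

Step 3
Reactants: 3 methyl (Z)-2-(3,4-dimethoxyphenyl)-3-(tosyloxy)prop-2-enoate; 4 3-(benzyloxy)phenol
Product: 5 methyl (Z)-3-[3-(benzyloxy)phenoxy]-2-(3,4-dimethoxyphenyl)prop-2-enoate
Conditions: 4 (1.0 equiv), K2CO3, DMF, 0 °C to rt
Reagents that add atoms: none
Why: Nucleophilic vinylic substitution by addition–elimination: the phenoxide of 4 adds to the unhindered acceptor carbon C3 and the very good tosylate leaving group departs before the transient ester enolate rotates, so the aryl vinyl ether should form with predominant retention of the Z geometry.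

Step 4
Reactants: 5 methyl (Z)-3-[3-(benzyloxy)phenoxy]-2-(3,4-dimethoxyphenyl)prop-2-enoate
Product: 6 (Z)-3-[3-(benzyloxy)phenoxy]-2-(3,4-dimethoxyphenyl)prop-2-enoic acid
Conditions: LiOH, THF/H2O, rt; then 1 M HCl to pH 3, 0 °C
Reagents that add atoms: lithium hydroxide (LiOH), [Li+].[OH-]
Why: Saponification (BAc2 ester hydrolysis), run without an alcohol cosolvent so that no alkoxide can exchange the aryloxy group; once the carboxylate has formed the alkene is no longer a Michael acceptor, which is why aryloxyacrylates in general survive this operation.

Step 5
Reactants: 6 (Z)-3-[3-(benzyloxy)phenoxy]-2-(3,4-dimethoxyphenyl)prop-2-enoic acid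
Product: 8 7-(benzyloxy)-3-(3,4-dimethoxyphenyl)-4H-chromen-4-one (7-benzyloxy-3',4'-dimethoxyisoflavone), via acyl chloride 7 (not isolated)
Conditions: (COCl)2, cat. DMF, CH2Cl2, 0 °C to rt, then evaporation; SnCl4 (2 equiv), CH2Cl2 (0.01 M), −78 to 0 °C; cold 1 M HCl
Reagents that add atoms: oxalyl chloride, O=C(Cl)C(=O)Cl (supplies the chlorine of 7; nothing of it remains in 8)
Why: Oxalyl chloride converts 6 into acyl chloride 7, SnCl4 ionises it to an acylium ion that the enol ether oxygen stabilises (ArO+=CH–C(Ar)=C=O), C4a of ring A attacks the acyl carbon, and loss of the proton from the arenium ion restores aromaticity. The closest known reaction type is the intramolecular Friedel–Crafts acylation by which 3-aryloxyacrylic and aryloxyfumaric acids are closed to chromones, the ring-closing half of a Simonis chromone synthesis. Ring C, the only ring formed, closes in a six-membered mode that is exo with respect to the acyl C=O and takes in the C4a–C8a edge of ring A; only C4–C4a is made and no stereocentre arises. The step needs regioselectivity between the two carbons ortho to O1: the one para to the benzyloxy group is unhindered and enjoys para donation, the one between the two oxygens is flanked on both sides, so the 7-benzyloxy and not the 5-benzyloxy isomer should result. It also needs the carboxyl carbon cis to the aryloxy group, which is built into 6 and is backed up by the low C2=C3 rotation barrier of the oxocarbenium–ketene form, the same equilibration that lets E-configured phenol–propiolate adducts close to chromones. Ring B cannot compete because it could only close a four-membered ring, dilution suppresses intermolecular acylation, and SnCl4 at low temperature, facing a benzyl ether that has no neighbouring donor for chelation, should leave O7 protected.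

Step 6
Reactants: 8 7-(benzyloxy)-3-(3,4-dimethoxyphenyl)-4H-chromen-4-one
Product: 9 3-(3,4-dimethoxyphenyl)-7-hydroxy-4H-chromen-4-one (7-hydroxy-3',4'-dimethoxyisoflavone)
Conditions: BCl3 (3 equiv), pentamethylbenzene (3 equiv), CH2Cl2, −78 °C; then H2O
Reagents that add atoms: none
Why: Lewis acid debenzylation with a non-basic cation scavenger: BCl3 activates the benzylic C–O bond, pentamethylbenzene traps the benzyl cation by Friedel–Crafts alkylation before it can reach ring B, and at −78 °C the two aryl methyl ethers and the C2=C3 bond, which hydrogenolysis might touch, should be left alone.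

Step 7
Reactants: 9 3-(3,4-dimethoxyphenyl)-7-hydroxy-4H-chromen-4-one; 10 prenyl bromide (1-bromo-3-methylbut-2-ene)
Product: 11 3-(3,4-dimethoxyphenyl)-7-[(3-methylbut-2-en-1-yl)oxy]-4H-chromen-4-one (7-prenyloxy-3',4'-dimethoxyisoflavone, the target)
Conditions: K2CO3, acetone, reflux
Reagents that add atoms: none
Why: Williamson ether synthesis: the acidic 7-OH, a vinylogous carboxylic acid through C4=O, is deprotonated by K2CO3 and its phenoxide displaces bromide at the primary allylic carbon by SN2, 9 offering no other nucleophilic site.

Compound list
1 | methyl (3,4-dimethoxyphenyl)acetate | COC(=O)Cc1ccc(OC)c(OC)c1 | starting material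
2 | methyl (Z)-2-(3,4-dimethoxyphenyl)-3-hydroxyprop-2-enoate | COC(=O)/C(=C\O)c1ccc(OC)c(OC)c1 | intermediate
3 | methyl (Z)-2-(3,4-dimethoxyphenyl)-3-(tosyloxy)prop-2-enoate | COC(=O)/C(=C\OS(=O)(=O)c1ccc(C)cc1)c1ccc(OC)c(OC)c1 | intermediate
4 | 3-(benzyloxy)phenol | Oc1cccc(OCc2ccccc2)c1 | starting material
5 | methyl (Z)-3-[3-(benzyloxy)phenoxy]-2-(3,4-dimethoxyphenyl)prop-2-enoate | COC(=O)/C(=C\Oc1cccc(OCc2ccccc2)c1)c1ccc(OC)c(OC)c1 | intermediate
6 | (Z)-3-[3-(benzyloxy)phenoxy]-2-(3,4-dimethoxyphenyl)prop-2-enoic acid | OC(=O)/C(=C\Oc1cccc(OCc2ccccc2)c1)c1ccc(OC)c(OC)c1 | intermediate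
7 | (Z)-3-[3-(benzyloxy)phenoxy]-2-(3,4-dimethoxyphenyl)prop-2-enoyl chloride | O=C(Cl)/C(=C\Oc1cccc(OCc2ccccc2)c1)c1ccc(OC)c(OC)c1 | intermediate
8 | 7-(benzyloxy)-3-(3,4-dimethoxyphenyl)-4H-chromen-4-one | O=c1c(-c2ccc(OC)c(OC)c2)coc2cc(OCc3ccccc3)ccc12 | intermediate
9 | 3-(3,4-dimethoxyphenyl)-7-hydroxy-4H-chromen-4-one | O=c1c(-c2ccc(OC)c(OC)c2)coc2cc(O)ccc12 | intermediate
10 | prenyl bromide (1-bromo-3-methylbut-2-ene) | CC(C)=CCBr | starting material
11 | 3-(3,4-dimethoxyphenyl)-7-[(3-methylbut-2-en-1-yl)oxy]-4H-chromen-4-one | COc1ccc(-c2coc3cc(OCC=C(C)C)ccc3c2=O)cc1OC | target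

Total step count: 7. Longest linear sequence: 7 steps (1 to 11).

The three steps most likely to fail

Risk 1, step 5. Several processes may interfere:
- Lewis acid-induced loss of the benzyl group, with benzyl transfer onto electron-rich ring B.
- Chloride-induced cleavage of the aryl vinyl ether before closure.
- Sluggish E-to-Z equilibration of any E material.
- Intermolecular acylation.

The fallback is the deoxybenzoin approach. It makes C4–C4a intermolecularly and closes ring C at C2 instead. It sets out from 1 and comes back to the route at 9. Saponification of 1 (NaOH, aqueous MeOH) gives (3,4-dimethoxyphenyl)acetic acid F1. Friedel–Crafts acylation of resorcinol with F1 in BF3·OEt2 at about 85 °C gives 1-(2,4-dihydroxyphenyl)-2-(3,4-dimethoxyphenyl)ethan-1-one F2. Vilsmeier-type formylation of the activated methylene of F2 with DMF, BF3·OEt2 and MsCl, followed by spontaneous cyclodehydration, closes the pyranone to 9. Step 7 then follows unchanged and no benzyl group is needed.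

Risk 2, step 3. The hard phenoxide may attack at sulfur rather than at C3, a sulfonyl transfer that merely returns the enolate of 2. The alkene geometry may also erode through reversible addition of phenoxide to the product. The fallback uses an electrophile with a single electrophilic site. It sets out from 2 and comes back at 5. Deoxychlorination of the vinylogous acid 2 with (chloromethylene)dimethyliminium chloride in CH2Cl2 gives methyl (Z)-3-chloro-2-(3,4-dimethoxyphenyl)prop-2-enoate F3; either geometry serves. The potassium phenoxide of 4 (K2CO3, DMF) then displaces chloride, the classical way from β-chloroacrylates to aryloxyacrylates, to give 5.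

Risk 3, step 4. Hydroxide may attack C3 in conjugate fashion and expel the phenoxide, in competition with slow hydrolysis of the hindered, cross-conjugated ester. The fallback breaks the O–CH3 bond instead of the acyl–oxygen bond. It sets out from 5 and comes back at 6. LiI in refluxing EtOAc dealkylates the methyl ester by SN2 attack of iodide at the methyl carbon, and dilute HCl then frees the acid. Iodide is too poor a conjugate donor to displace the aryloxy group, and the aryl ethers are untouched at this temperature. No new compound is made on this way (F0).

Further compounds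
F1 | step 5 | (3,4-dimethoxyphenyl)acetic acid | OC(=O)Cc1ccc(OC)c(OC)c1
F2 | step 5 | 1-(2,4-dihydroxyphenyl)-2-(3,4-dimethoxyphenyl)ethan-1-one | O=C(Cc1ccc(OC)c(OC)c1)c1ccc(O)cc1O
F3 | step 3 | methyl (Z)-3-chloro-2-(3,4-dimethoxyphenyl)prop-2-enoate | COC(=O)/C(=C\Cl)c1ccc(OC)c(OC)c1
F0 | step 4 | none | none
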